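# Synthesis plan for 2,3,5-tribromo-6-(3,5-dibromo-2-methoxyphenoxy)phenol (14)

## The problem

Compound 14 is a diaryl ether of two different bromocatechol units. Ring A is numbered C1 (O-aryl), C2 (OMe), C3 (Br), C4 (H), C5 (Br), C6 (H); ring B is numbered C1' (ether oxygen), C2' (Br), C3' (H), C4' (Br), C5' (Br), C6' (OH). There is no stereocentre and no configurationally stable axis, so the task is purely regiochemical: five bromines and four oxygens must each reach one defined carbon.

The ether oxygen is flanked on ring B by C2'–Br and C6'–O and is bonded to a ring A carbon next to C2–OMe. A copper- or palladium-catalysed C–O coupling would have to make this hindered bond while sparing up to five C–Br bonds, and an SNAr reaction would need an activating group that the target lacks.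

Ring B cannot be made by brominating a free C6' phenol, because C3', para to that hydroxyl, is the one unsubstituted position. The bromines at C2' and C4' are ortho and para to O1', so O1' must be the free, directing hydroxyl while O6' is masked and C5'–Br is already present. Ring A is complementary: its bromines at C3 and C5 are ortho and para to the C2 oxygen, and nothing is directed by the C1 oxygen.

The groups that will not tolerate rough treatment are:
- the aryl C–Br bonds (reducing metals, hydrogenolysis, halogen–metal exchange);
- the C3'–H between two bromines, which invites halogen migration under strong amide bases;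
- the electron-rich halophenols, which oxidize to quinones.

At the end a methyl ether on ring A must also be told apart from a free hydroxyl on ring B.

The feature that opens the key step is in ring A: C2 bears oxygen, C5 para to it bears bromine, and C4 and C6 are unsubstituted CH. This is the pattern of a phenol assembled from a ketone (C1–C2–C3, with the ring B oxygen already on C1) and 2-bromomalonaldehyde (C4–C5–C6), so ring A can be built onto the ether oxygen instead of being coupled to it.

## Retrosynthesis

**14 to 13.** The last bond cut is the acetal C–O bond at O6', which traces 14 to its methoxymethyl ether 13. The ring B hydroxyl must stay masked to the end so that it neither directs bromination nor competes in the alkylations, and because a free bromocatechol is easily oxidized. An acetal is preferred over a benzyl ether, whose hydrogenolysis would attack C–Br, and over a second alkyl ether, whose Lewis acid cleavage would have to spare the C2 methyl ether. The forward step needs only a mild acid-catalysed exchange that leaves the methyl and diaryl ethers alone.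

**13 to 12 to 11.** The O–CH3 bond and then the C3–Br bond of ring A are cut, leading through phenol 12 to phenol 11. The order matters. With the C2 oxygen free it is the strongest donor in the molecule, and its para position (C5) and one ortho position (C1) are occupied, so bromination can only go to C3. After methylation the C1 and C2 oxygens would be comparable donors and C4 and C6 would compete. Compound 11 is simpler by one bromine and one methyl group. The forward steps need ring selectivity, which is expected because ring B is deactivated by three bromines and its only C–H lies between two of them, and then an ordinary phenol methylation.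

**11 to 7 and 8.** Ring A of 11 is opened at C1–C6 and C3–C4, dividing it into the C1–C2–C3 unit of ketone 7 and the C4–C5–C6 unit of dialdehyde 8.
- The neighbouring cut, the aryl–oxygen bond at C1, would return two bromoarenes. It would demand a metal-catalysed coupling at a doubly ortho-substituted oxygen beside several C–Br bonds, or an SNAr reaction on an unactivated ring A partner.
- The ring construction avoids both, because the hindered oxygen is first attached to an sp3 carbon and the arene is then built around it.
- The simplification is large: all of ring A with its C5 bromine comes from a three-carbon dialdehyde and the acetonyl group of 7.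
- The forward reaction must form two C–C bonds at the terminal carbons of 8, keep its C–Br bond and the aryloxy group of 7, and aromatize by loss of two molecules of water.
- Compound 8 is a strong carbon acid whose enolate, unlike that of the nitro analogue, is a poor electrophile. The condensation is therefore planned under secondary amine and carboxylic acid mediation, where 8 reacts as its vinamidinium ion 9 and the first C–C bond gives the open-chain aminodienone 10.

**7 to 5 and 6.** The O–CH2 bond of 7 is cut to phenol 5 and chloroacetone 6. Substitution at a primary α-keto carbon is little affected by the two ortho substituents around O1' that would burden any aryl–oxygen coupling, and 6 is a commodity. The forward step must O-alkylate an acidic, hindered phenoxide faster than 6 condenses with itself.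

**5 to 4.** The C2'–Br and C4'–Br bonds of 5 are cut, leading to monobromophenol 4. These carbons are ortho and para to O1', which is free in 4, whereas O6' is an acetal flanked on both sides and C5'–Br is already present. The position para to O6' (C3') is meta to the free hydroxyl and should stay untouched. Cutting C5'–Br instead would require bromination meta to the directing hydroxyl. The forward step is a double electrophilic bromination that must stop at two and must not release free acid.

**4 to 2 to 1.** The C1'–O bond of 4 is traced to the formyl group of aldehyde 2, by aryl migration to oxygen in a peracid oxidation and cleavage of the formate 3. The acetal of 2 is traced to the hydroxyl of commercial 1. With these two cuts the catechol oxygens are never equivalent: one is the hydroxyl of 1 and is protected while the other is still a carbon substituent. No selective monoprotection of an unsymmetrical catechol is needed, and 1 already holds C5'–Br in the right place.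

## Roads not taken

**Alternative 1:** The cut is at the three C–Br bonds of ring B (C2', C4', C5'). They would be formed together on the diaryl ether A2, N-[3-(3,5-dibromo-2-methoxyphenoxy)-4-hydroxyphenyl]acetamide, whose acetamido group sits on C3'. In the forward key step A2 would undergo threefold electrophilic bromination to give A1, N-[2,3,6-tribromo-5-(3,5-dibromo-2-methoxyphenoxy)-4-hydroxyphenyl]acetamide. Amide hydrolysis, diazotization and reduction would then remove the nitrogen to give 14.
- Merits: the nitrogen blocks exactly the position para to the C6' hydroxyl that must stay free, and it directs to both its neighbours, so the awkward ring B pattern is written in one operation on an unbrominated ring.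
- Weak points:
  - The third bromine must enter a ring that already holds two, next to the acetamido group, while C4 and C6 of ring A (para and ortho to the ether oxygen) compete.
  - An acetanilide flanked by two bromines is slow to hydrolyse.
  - Diazotization of a para-aminophenol leads to a quinone diazide, and the aminophenol is readily oxidized to a quinone imine, so the deamination is the least secure part.
  - The ether bond of A2 must still be made by a coupling next to the two C–Br bonds of ring A, which this strategy leaves unsolved.
- Comparison: this road is better in that ring B could start from a cheap aminophenol and receive all its bromines in one step, whereas the chosen plan spends four steps on phenol 5. Against that, the chosen plan introduces no atom that must be removed again over three further steps, and it forms the ether bond without any metal near C–Br.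

**Alternative 2:** Ring A is carried as a saturated ketone. The cut removes the aromatic unsaturation and the C3–Br and C5–Br bonds, leading to the racemic A4, 2-[2,4,5-tribromo-6-(propan-2-yloxy)phenoxy]cyclohexan-1-one. In the forward key step A4 would be treated with an excess of buffered brominating agent. Repeated α-bromination and dehydrobromination would aromatize the ring and brominate ortho and para to the new hydroxyl, giving A3, 2,4-dibromo-6-[2,4,5-tribromo-6-(propan-2-yloxy)phenoxy]phenol. Methylation and cleavage of the isopropyl ether would follow.
- Merits: the ether oxygen is again attached by substitution at an sp3 carbon, the reagents are cheap, and aromatization plus both ring A bromines come in one step.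
- Weak points:
  - α-Bromination also occurs at C1, which bears the aryloxy group, and the resulting α-bromo-α-aryloxy ketone can ionize and expel the ring B phenoxide.
  - The sequence passes through polybromo ketones whose eliminations are not always clean.
  - About four equivalents of acid are released with heating, which rules out an acetal on O6' and forces a robust alkyl ether.
  - Removing that ether at the end needs a Lewis acid that must spare the C2 methyl ether next to the ether oxygen.
- Comparison: this road is shorter by one step and uses simpler reagents. The chosen plan sets against it a ring A whose substituents are fixed by the connectivity of 7 and 8, near-neutral conditions throughout, and an end game that is a mild acetal cleavage.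

**Alternative 3:** Ring A is cut at C1–C6 and C2–C3 into the diene A7, 3,5-dibromo-2H-pyran-2-one, and the ketene silyl acetal A6, {1-methoxy-2-[2,4,5-tribromo-6-(methoxymethoxy)phenoxy]ethenoxy}trimethylsilane. On heating, [4+2] cycloaddition followed by decarboxylative aromatization, with expulsion of the silyloxy group, would give A5, 1,5-dibromo-2-methoxy-3-[2,4,5-tribromo-6-(methoxymethoxy)phenoxy]benzene. A5 has the same structure as 13.
- Merits: the route is convergent. Both ring A bromines and the methoxy group arrive in the ring-forming step, so the separate bromination and methylation of the chosen plan disappear.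
- Weak points:
  - A7 is not a stock chemical and must be prepared.
  - Making A6 requires enolization of an aryloxyacetate next to a ring whose C3'–H lies between two bromines, where amide bases can trigger halogen migration. A6 is also a hindered, moisture-sensitive tetrasubstituted alkene.
  - The C2–C3 bond must form between a fully substituted acetal carbon and the bromine-bearing carbon of A7.
  - The bridged lactone needs heat to lose carbon dioxide.
  - The final elimination can expel either the silyloxy or the methoxy group.
- Comparison: this road is two steps shorter after the ring B phenol. The chosen plan sets against it two purchasable partners, no strong base or silyl enol ether on a polybrominated arene, and C–C bond formation at unhindered terminal CH carbons.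

Key step: step 5

## Route

Assumption: compounds 1, 6 and 8 are purchased, and 8 is handled as its stable enol form.

Step 1
Reactants: 1 3-bromo-2-hydroxybenzaldehyde
Product: 2 3-bromo-2-(methoxymethoxy)benzaldehyde
Conditions: MOMCl, iPr2NEt, CH2Cl2, 0 °C → rt
Reagents that add atoms: chloromethyl methyl ether (MOMCl), COCCl
Why: O-alkylation of the phenol with the α-chloro ether (methoxymethyl protection); the hydrogen bond to the formyl group slows the reaction but does not prevent it, and nothing else in 1 is nucleophilic.

Step 2
Reactants: 2 3-bromo-2-(methoxymethoxy)benzaldehyde
Product: 4 3-bromo-2-(methoxymethoxy)phenol, via aryl formate 3 (not isolated)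
Conditions: mCPBA, CH2Cl2, 0 °C → rt; aq. NaHCO3 wash; then Et3N (cat.), MeOH, rt
Reagents that add atoms: 3-chloroperbenzoic acid (mCPBA), OOC(=O)c1cccc(Cl)c1
Why: Baeyer–Villiger (Dakin-type) oxidation of an ortho-alkoxybenzaldehyde, in which the aryl group migrates in the Criegee intermediate to give formate 3, followed by base-catalysed methanolysis of the labile aryl formate. The acetal and the C–Br bond are inert to the peracid, and the phenol stays masked as its formate until the oxidant has been removed.

Step 3
Reactants: 4 3-bromo-2-(methoxymethoxy)phenol
Product: 5 2,4,5-tribromo-6-(methoxymethoxy)phenol
Conditions: NBS (2.05 equiv), MeCN, 0 °C → rt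
Reagents that add atoms: N-bromosuccinimide, O=C1CCC(=O)N1Br
Why: Electrophilic aromatic bromination directed by the free hydroxyl to its open ortho (C2') and para (C4') positions. The acetal oxygen is flanked on both sides, twisted out of conjugation and a weaker donor, so C3' (para to it, meta to the hydroxyl) should stay free, and NBS releases no stoichiometric HBr that could cleave the acetal.

Step 4
Reactants: 5 2,4,5-tribromo-6-(methoxymethoxy)phenol; 6 1-chloropropan-2-one (chloroacetone)
Product: 7 1-[2,4,5-tribromo-6-(methoxymethoxy)phenoxy]propan-2-one
Conditions: K2CO3, DMF, rt → 40 °C
Reagents that add atoms: none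
Why: Williamson ether synthesis by SN2 at the primary α-keto carbon; the acidic tribromophenol is fully deprotonated by carbonate, and the activated chloride compensates for the hindrance around the oxygen.

Step 5
Reactants: 7 1-[2,4,5-tribromo-6-(methoxymethoxy)phenoxy]propan-2-one; 8 2-bromopropanedial (2-bromomalonaldehyde)
Product: 11 4-bromo-2-[2,4,5-tribromo-6-(methoxymethoxy)phenoxy]phenol, via bromovinamidinium acetate 9 (not isolated), via open-chain aminodienone 10 (not isolated)
Conditions: pyrrolidine (2.2 equiv), AcOH (2.2 equiv), EtOH, rt → 60 °C
Reagents that add atoms: none
Why: Pyrrolidinium acetate turns 8 into the 2-bromovinamidinium ion 9, an electrophile at both terminal carbons, and the ketone into its enamine or enol, which avoids the poorly electrophilic sodium enolate that 8 would form under hydroxide. The aryloxy-bearing α-carbon of 7 adds to one terminus of 9 and pyrrolidine is lost, which forms C1–C6 and gives the push-pull dienone 10. After E/Z equilibration of 10 the methyl-derived α-carbon attacks the remaining iminium terminus in a Mannich-type 6-(enolendo)-exo-trig closure that forms C3–C4 and closes ring A (a 6π-electrocyclization of the derived trienol would make the same bond). Loss of the second pyrrolidine and enolization of the cyclohexadienone give phenol 11, so amine and acid are both returned. The closest known reaction types are the synthesis of para-nitrophenols from sodium nitromalonaldehyde and ketones and the phenol-forming condensation of vinamidinium salts with ketones that have two enolizable α-positions. No stereocentre is formed. Regiochemistry needs no control, because the three-carbon electrophile is symmetric and either order of bond formation puts the ketone oxygen at C2 and the bromine para to it at C5. The chemoselectivity that is needed, C–C bond formation instead of loss of bromide or of the ring B aryloxide, rests on the bromine sitting on the central electron-rich carbon of 9, where it is neither displaceable nor a positive-halogen donor, and on the aryloxy group having no β-relationship to a carbanionic site.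

Step 6
Reactants: 11 4-bromo-2-[2,4,5-tribromo-6-(methoxymethoxy)phenoxy]phenol
Product: 12 2,4-dibromo-6-[2,4,5-tribromo-6-(methoxymethoxy)phenoxy]phenol
Conditions: NBS (1.0 equiv), iPr2NH (cat.), CH2Cl2, 0 °C
Reagents that add atoms: N-bromosuccinimide, O=C1CCC(=O)N1Br
Why: Amine-catalysed ortho-bromination of a phenol whose para position (C5) and other ortho position (C1) are occupied, so only C3 can react; ring B is deactivated by three bromines and its single C–H is shielded between two of them.

Step 7
Reactants: 12 2,4-dibromo-6-[2,4,5-tribromo-6-(methoxymethoxy)phenoxy]phenol
Product: 13 1,5-dibromo-2-methoxy-3-[2,4,5-tribromo-6-(methoxymethoxy)phenoxy]benzene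
Conditions: MeI, K2CO3, DMF, rt
Reagents that add atoms: iodomethane, CI
Why: Williamson O-methylation of the only free hydroxyl; the small electrophile reaches the di-ortho-substituted phenoxide without difficulty.

Step 8
Reactants: 13 1,5-dibromo-2-methoxy-3-[2,4,5-tribromo-6-(methoxymethoxy)phenoxy]benzene
Product: 14 2,3,5-tribromo-6-(3,5-dibromo-2-methoxyphenoxy)phenol
Conditions: HCl (cat.), MeOH–THF, 40 °C
Reagents that add atoms: none
Why: Acid-catalysed acetal exchange removes the methoxymethyl group as dimethoxymethane; aryl methyl ether, diaryl ether and C–Br bonds are inert to dilute acid.

## Compound list

1 | 3-bromo-2-hydroxybenzaldehyde | O=Cc1cccc(Br)c1O | starting material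
2 | 3-bromo-2-(methoxymethoxy)benzaldehyde | COCOc1c(Br)cccc1C=O | intermediate
3 | 3-bromo-2-(methoxymethoxy)phenyl formate | COCOc1c(Br)cccc1OC=O | intermediate (not isolated)
4 | 3-bromo-2-(methoxymethoxy)phenol | COCOc1c(Br)cccc1O | intermediate
5 | 2,4,5-tribromo-6-(methoxymethoxy)phenol | Oc1c(Br)cc(Br)c(Br)c1OCOC | intermediate
6 | 1-chloropropan-2-one (chloroacetone) | CC(=O)CCl | starting material
7 | 1-[2,4,5-tribromo-6-(methoxymethoxy)phenoxy]propan-2-one | CC(=O)COc1c(Br)cc(Br)c(Br)c1OCOC | intermediate
8 | 2-bromopropanedial (2-bromomalonaldehyde) | O=CC(Br)C=O | starting material
9 | 1-[2-bromo-3-(pyrrolidin-1-yl)prop-2-en-1-ylidene]pyrrolidin-1-ium acetate | BrC(C=[N+]1CCCC1)=CN1CCCC1.CC(=O)[O-] | intermediate (not isolated)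
10 | 5-bromo-6-(pyrrolidin-1-yl)-3-[2,4,5-tribromo-6-(methoxymethoxy)phenoxy]hexa-3,5-dien-2-one (alkene geometries mobile, not defined) | CC(=O)C(Oc1c(Br)cc(Br)c(Br)c1OCOC)=CC(Br)=CN1CCCC1 | intermediate (not isolated)
11 | 4-bromo-2-[2,4,5-tribromo-6-(methoxymethoxy)phenoxy]phenol | Oc1ccc(Br)cc1Oc1c(Br)cc(Br)c(Br)c1OCOC | intermediate
12 | 2,4-dibromo-6-[2,4,5-tribromo-6-(methoxymethoxy)phenoxy]phenol | Oc1c(Br)cc(Br)cc1Oc1c(Br)cc(Br)c(Br)c1OCOC | intermediate
13 | 1,5-dibromo-2-methoxy-3-[2,4,5-tribromo-6-(methoxymethoxy)phenoxy]benzene | COc1c(Br)cc(Br)cc1Oc1c(Br)cc(Br)c(Br)c1OCOC | intermediate
14 | 2,3,5-tribromo-6-(3,5-dibromo-2-methoxyphenoxy)phenol | COc1c(Br)cc(Br)cc1Oc1c(Br)cc(Br)c(Br)c1O | target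

## Step count and risk

Total: 8 steps. Longest linear sequence: 8 steps (1 to 14); 6 and 8 enter as purchased reagents.

**Step 5 (key step).**
- What may go wrong: the condensation may stall after the first C–C bond, leaving the open-chain aminodienone unclosed. The ketone may be consumed by self-condensation or by displacement of the ring B phenoxide at its α-carbon, since that phenoxide is a fair leaving group. The halodialdehyde is also less well documented in this annulation than its nitro analogue.
- Fallback (sets out from 5, returns at 11): phenol 5 is arylated by SNAr with 4-bromo-2-fluorobenzaldehyde (O=Cc1ccc(Br)cc1F; K2CO3, DMF, 110 °C), the fluoride ortho to the formyl group being displaced, to give 4-bromo-2-[2,4,5-tribromo-6-(methoxymethoxy)phenoxy]benzaldehyde F1. Baeyer–Villiger oxidation with mCPBA in CH2Cl2 gives 4-bromo-2-[2,4,5-tribromo-6-(methoxymethoxy)phenoxy]phenyl formate F2, and methanolysis (Et3N, MeOH) releases 11. This gives up the ring construction but still makes the ether bond without a transition metal.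

**Step 2.**
- What may go wrong: hydride migration may compete with aryl migration, leading to over-oxidation to the carboxylic acid. The ring carries a bromine, and its alkoxy donor is twisted between two ortho substituents. The acetal may also be partly lost in the acidic peracid medium.
- Fallback (sets out from 1, returns at 4): Dakin oxidation of the free salicylaldehyde 1 (H2O2, aq. NaOH), in which the ortho-oxido group drives aryl migration, gives 3-bromobenzene-1,2-diol F3. The bulky tert-butyldiphenylsilyl chloride (imidazole, DMF) should silylate the hydroxyl that has no bromine neighbour, giving 2-bromo-6-[(tert-butyldiphenylsilyl)oxy]phenol F4. MOMCl with iPr2NEt then gives [3-bromo-2-(methoxymethoxy)phenoxy](tert-butyl)diphenylsilane F5, and Bu4NF in THF removes the silyl group to give 4. Silyl migration between the two oxygens before the acetal is installed is the point to watch.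

**Step 4.**
- What may go wrong: O-alkylation of the doubly ortho-substituted, weakly nucleophilic phenoxide may be slow, while chloroacetone is consumed by base-induced self-condensation.
- Fallback (sets out from 5, returns at 7): alkylation with 3-chloro-2-methylprop-1-ene (K2CO3, DMF, 60 °C), an electrophile that tolerates heating with base, gives 1,2,5-tribromo-3-(methoxymethoxy)-4-[(2-methylprop-2-en-1-yl)oxy]benzene F6. Ozonolysis (O3, CH2Cl2–MeOH, −78 °C; then Me2S) cleaves the 1,1-disubstituted alkene to ketone 7; the electron-poor arene and the acetal should not react with ozone at this temperature.

## Further compounds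

F1 | step 5 | 4-bromo-2-[2,4,5-tribromo-6-(methoxymethoxy)phenoxy]benzaldehyde | O=Cc1ccc(Br)cc1Oc1c(Br)cc(Br)c(Br)c1OCOC
F2 | step 5 | 4-bromo-2-[2,4,5-tribromo-6-(methoxymethoxy)phenoxy]phenyl formate | O=COc1ccc(Br)cc1Oc1c(Br)cc(Br)c(Br)c1OCOC
F3 | step 2 | 3-bromobenzene-1,2-diol | Oc1cccc(Br)c1O
F4 | step 2 | 2-bromo-6-[(tert-butyldiphenylsilyl)oxy]phenol | Oc1c(Br)cccc1O[Si](c1ccccc1)(c1ccccc1)C(C)(C)C
F5 | step 2 | [3-bromo-2-(methoxymethoxy)phenoxy](tert-butyl)diphenylsilane | COCOc1c(Br)cccc1O[Si](c1ccccc1)(c1ccccc1)C(C)(C)C
F6 | step 4 | 1,2,5-tribromo-3-(methoxymethoxy)-4-[(2-methylprop-2-en-1-yl)oxy]benzene | CC(=C)COc1c(Br)cc(Br)c(Br)c1OCOC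
A1 | alternative 1 | N-[2,3,6-tribromo-5-(3,5-dibromo-2-methoxyphenoxy)-4-hydroxyphenyl]acetamide | COc1c(Br)cc(Br)cc1Oc1c(Br)c(NC(C)=O)c(Br)c(Br)c1O
A2 | alternative 1 | N-[3-(3,5-dibromo-2-methoxyphenoxy)-4-hydroxyphenyl]acetamide | COc1c(Br)cc(Br)cc1Oc1cc(NC(C)=O)ccc1O
A3 | alternative 2 | 2,4-dibromo-6-[2,4,5-tribromo-6-(propan-2-yloxy)phenoxy]phenol | Oc1c(Br)cc(Br)cc1Oc1c(Br)cc(Br)c(Br)c1OC(C)C
A4 | alternative 2 | 2-[2,4,5-tribromo-6-(propan-2-yloxy)phenoxy]cyclohexan-1-one (racemic) | O=C1CCCCC1Oc1c(Br)cc(Br)c(Br)c1OC(C)C
A5 | alternative 3 | 1,5-dibromo-2-methoxy-3-[2,4,5-tribromo-6-(methoxymethoxy)phenoxy]benzene | COc1c(Br)cc(Br)cc1Oc1c(Br)cc(Br)c(Br)c1OCOC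
A6 | alternative 3 | {1-methoxy-2-[2,4,5-tribromo-6-(methoxymethoxy)phenoxy]ethenoxy}trimethylsilane (alkene geometry not defined) | COC(O[Si](C)(C)C)=COc1c(Br)cc(Br)c(Br)c1OCOC
A7 | alternative 3 | 3,5-dibromo-2H-pyran-2-one | O=C1OC=C(Br)C=C1Br
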